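**Retrosynthetic overview**

- The route rests on ring A: its oxygens at C5 and C7 are 1,3-related and C8 carries a methoxy group next to the ring-fusion carbon C8a. C5 can therefore be an ester carbon on C4a, and C8–C7–C6 a 1-methoxy-2-oxopropyl chain on C8a of a finished ring C.
- Key disconnection C5–C6 (intramolecular Claisen acylation, then aromatisation): flavone 15 ⇒ 4-pyranone-3-carboxylate 13.
- Ring C is opened at O1–C8a (cyclodehydration) to the 2-acyl-3,5-diketo ester 11. This is cut at C4a–C8a into diketo ester 5 and acid chloride 10, and 5 at C2–C3 into Weinreb amide 3 and the dianion of ethyl 4-(benzyloxy)acetoacetate 4.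
- Ring order: ring B is bought, ring C closes in step 9, ring A closes in step 10; 7-O-methylation and hydrogenolysis of both benzyl ethers finish the route.

Key step: step 10

Remark: the target has no stereocentre. The sp3 carbons alpha to carbonyl groups in 5, 7, 8, 9, 10, 11, 12, 13 and 14 are racemic or enolisable and end as sp2 carbons; the open-chain polycarbonyl compounds are drawn as keto tautomers although they should be largely enolised.

**Route**

Step 1
Reactants: 1 2-hydroxy-4-methoxybenzoic acid
Product: 2 benzyl 2-(benzyloxy)-4-methoxybenzoate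
Conditions: BnBr (2.3 equiv), K2CO3, DMF, 60 °C
Reagents that add atoms: benzyl bromide, BrCc1ccccc1
Why: Williamson O-alkylation under carbonate base benzylates both the carboxylate and the hydrogen-bonded phenol, so one operation protects the 2'-oxygen and gives an ester ready for amidation.

Step 2
Reactants: 2 benzyl 2-(benzyloxy)-4-methoxybenzoate
Product: 3 2-(benzyloxy)-N,4-dimethoxy-N-methylbenzamide
Conditions: MeNH(OMe)·HCl (1.5 equiv), i-PrMgCl (3 equiv), THF, −20 → 0 °C; then 1 M HCl
Reagents that add atoms: N,O-dimethylhydroxylamine hydrochloride, CNOC.Cl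
Why: the chloromagnesium amide formed from the amine salt and i-PrMgCl converts the ester into the Weinreb amide by acyl substitution, and the chelated tetrahedral adducts of this amide later stop acylation at the ketone stage.

Step 3
Reactants: 4 ethyl 4-(benzyloxy)-3-oxobutanoate; 3 2-(benzyloxy)-N,4-dimethoxy-N-methylbenzamide
Product: 5 ethyl 4-(benzyloxy)-5-[2-(benzyloxy)-4-methoxyphenyl]-3,5-dioxopentanoate
Conditions: LiN(i-Pr)2 (LDA, 2.2 equiv), THF, −78 → −20 °C; then 3, −78 → 0 °C; then cold 1 M HCl
Reagents that add atoms: none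
Why: gamma-acylation of a beta-keto ester dianion, in which the second deprotonation takes place at the benzyloxy-bearing C4, this more reactive carbanion adds to the Weinreb amide, and the chelated adduct collapses to the 3,5-diketo ester only on acid work-up, so over-addition and proton quench of the dianion by the product should both be avoided.

Step 4
Reactants: 6 methyl methoxyacetate
Product: 7 methyl 2-methoxy-3-oxobutanoate (racemic)
Conditions: LiN(i-Pr)2 (LDA, 2 equiv), 6 (2 equiv), THF, −78 °C; then AcCl (1 equiv), −78 °C; then 1 M HCl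
Reagents that add atoms: acetyl chloride, CC(Cl)=O
Why: directed crossed Claisen condensation in which the preformed lithium enolate of the alpha-methoxy ester is C-acylated by acetyl chloride, the second equivalent of enolate taking up the acidic proton of the beta-keto ester formed.

Step 5
Reactants: 7 methyl 2-methoxy-3-oxobutanoate
Product: 8 methyl 2-methoxy-2-(2-methyl-1,3-dioxolan-2-yl)acetate (racemic)
Conditions: HOCH2CH2OH, p-TsOH (cat.), toluene, reflux, Dean–Stark trap
Reagents that add atoms: ethylene glycol, OCCO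
Why: acid-catalysed ketalisation with azeotropic removal of water masks the ketone as a 1,3-dioxolane, which makes a stable acid chloride possible and keeps this ketone out of the later pyranone closure.

Step 6
Reactants: 8 methyl 2-methoxy-2-(2-methyl-1,3-dioxolan-2-yl)acetate
Product: 9 sodium 2-methoxy-2-(2-methyl-1,3-dioxolan-2-yl)acetate (racemic)
Conditions: NaOH (1.0 equiv), MeOH/H2O, rt; evaporate and dry by toluene azeotrope
Reagents that add atoms: sodium hydroxide, [Na+].[OH-]
Why: saponification of the unhindered alpha-alkoxy methyl ester with one equivalent of hydroxide gives the carboxylate salt directly, so the acid-labile dioxolane never meets an acidic work-up.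

Step 7
Reactants: 9 sodium 2-methoxy-2-(2-methyl-1,3-dioxolan-2-yl)acetate
Product: 10 2-methoxy-2-(2-methyl-1,3-dioxolan-2-yl)acetyl chloride (racemic, used crude)
Conditions: (COCl)2 (1.1 equiv), DMF (cat.), CH2Cl2, 0 °C → rt; filter, evaporate
Reagents that add atoms: oxalyl chloride, O=C(Cl)C(Cl)=O
Why: a carboxylate salt and oxalyl chloride give the acid chloride with NaCl, CO and CO2 as the only by-products, so no hydrogen chloride is set free to open the dioxolane.

Step 8
Reactants: 5 ethyl 4-(benzyloxy)-5-[2-(benzyloxy)-4-methoxyphenyl]-3,5-dioxopentanoate; 10 2-methoxy-2-(2-methyl-1,3-dioxolan-2-yl)acetyl chloride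
Product: 11 ethyl 4-(benzyloxy)-5-[2-(benzyloxy)-4-methoxyphenyl]-2-[2-methoxy-2-(2-methyl-1,3-dioxolan-2-yl)acetyl]-3,5-dioxopentanoate (diastereomer mixture)
Conditions: MgCl2 (1.2 equiv), pyridine (2.5 equiv), CH2Cl2, 0 °C → rt; then cold 1 M HCl
Reagents that add atoms: none
Why: magnesium-mediated soft enolisation and C-acylation of a beta-keto ester, in which C2 is the only methylene between two carbonyl groups and its acylation gives a triacylmethane held as a stable magnesium chelate, whereas acylation at the fully substituted C4 or on an enol oxygen is reversible under the conditions.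

Step 9
Reactants: 11 ethyl 4-(benzyloxy)-5-[2-(benzyloxy)-4-methoxyphenyl]-2-[2-methoxy-2-(2-methyl-1,3-dioxolan-2-yl)acetyl]-3,5-dioxopentanoate
Product: 13 ethyl 5-(benzyloxy)-6-[2-(benzyloxy)-4-methoxyphenyl]-2-(1-methoxy-2-oxopropyl)-4-oxo-4H-pyran-3-carboxylate (racemic), via dioxolane-protected pyranone 12 (not isolated)
Conditions: p-TsOH (anhydrous, 0.3 equiv), 4 Å molecular sieves, CH2Cl2, 40 °C; then filter, TFA/H2O (9:1), rt
Reagents that add atoms: water, O
Why: acid-catalysed cyclodehydration of a 1,3,5-tricarbonyl unit to a 4-pyranone, in which the enol oxygen of one terminal ketone adds to the other ketone (far more electrophilic than the ester, so 2-pyranone formation is not expected), the sieves take up the water so that the dioxolane survives until ring C is closed, and aqueous trifluoroacetic acid then hydrolyses the ketal.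

Step 10
Reactants: 13 ethyl 5-(benzyloxy)-6-[2-(benzyloxy)-4-methoxyphenyl]-2-(1-methoxy-2-oxopropyl)-4-oxo-4H-pyran-3-carboxylate
Product: 15 3-(benzyloxy)-2-[2-(benzyloxy)-4-methoxyphenyl]-5,7-dihydroxy-8-methoxy-4H-chromen-4-one, via triketone tautomer 14 (not isolated)
Conditions: KOt-Bu (3.5 equiv), THF, N2, 0 → 40 °C; then 1 M HCl
Reagents that add atoms: none
Why: Proposed new method: tert-butoxide first removes the doubly activated C8–H of 13, which shields ring C from nucleophiles, and the methyl ketone enolate in equilibrium with this anion adds to the neighbouring ester carbonyl to form the C5–C6 bond, after which loss of ethoxide gives triketone 14 and enolisation gives the bis-phenoxide of 15. The closest known reactions are the alkoxide-mediated Claisen cyclisation of ortho-(2-oxopropyl)benzoates to naphthalene-1,3-diols and the Claisen closures of poly-beta-carbonyl chains to phloroglucinol-type rings, but the same closure on a 4-pyranone-3-carboxylate is not established. Ring A closes in a 6-exo-trig mode, the carbanion at C6 attacking the exocyclic ester C=O. No stereocentre is formed, and the racemic C8 centre of 13 becomes an sp2 carbon of ring A. The step needs C-acylation through the methyl enolate instead of O-acylation by the C8 enolate oxygen or attack at the ring carbonyl C4: C4 lies trans to the side chain across the C4a=C8a bond and cannot be reached, an enol lactone from O-attack would be reopened by the ethoxide set free, and only the C-acylation path ends in an irreversible aromatisation. Because O1 and C8a already belong to ring C, the methoxy group can only end up at C8.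

Step 11
Reactants: 15 3-(benzyloxy)-2-[2-(benzyloxy)-4-methoxyphenyl]-5,7-dihydroxy-8-methoxy-4H-chromen-4-one
Product: 16 3-(benzyloxy)-2-[2-(benzyloxy)-4-methoxyphenyl]-5-hydroxy-7,8-dimethoxy-4H-chromen-4-one
Conditions: MeI (1.1 equiv), K2CO3 (1.5 equiv), acetone, rt → 40 °C
Reagents that add atoms: iodomethane, CI
Why: Williamson methylation with a slight excess of MeI takes place at the more acidic 7-hydroxyl, because the 5-hydroxyl is locked in a hydrogen bond to the C4 carbonyl and reacts only under forcing conditions.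

Step 12
Reactants: 16 3-(benzyloxy)-2-[2-(benzyloxy)-4-methoxyphenyl]-5-hydroxy-7,8-dimethoxy-4H-chromen-4-one
Product: 17 3,5,2'-trihydroxy-7,8,4'-trimethoxyflavone
Conditions: H2 (1 atm), 10% Pd/C, EtOAc/MeOH, rt
Reagents that add atoms: none
Why: catalytic hydrogenolysis cleaves the enol benzyl ether at C3 and the aryl benzyl ether at C2' under conditions that should leave the methyl ethers and the chromone untouched.

**Compound list**

1 | 2-hydroxy-4-methoxybenzoic acid | COc1ccc(C(=O)O)c(O)c1 | starting material
2 | benzyl 2-(benzyloxy)-4-methoxybenzoate | COc1ccc(C(=O)OCc2ccccc2)c(OCc2ccccc2)c1 | intermediate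
3 | 2-(benzyloxy)-N,4-dimethoxy-N-methylbenzamide | COc1ccc(C(=O)N(C)OC)c(OCc2ccccc2)c1 | intermediate
4 | ethyl 4-(benzyloxy)-3-oxobutanoate | CCOC(=O)CC(=O)COCc1ccccc1 | starting material
5 | ethyl 4-(benzyloxy)-5-[2-(benzyloxy)-4-methoxyphenyl]-3,5-dioxopentanoate (racemic, keto form drawn) | CCOC(=O)CC(=O)C(OCc1ccccc1)C(=O)c1ccc(OC)cc1OCc1ccccc1 | intermediate
6 | methyl methoxyacetate | COCC(=O)OC | starting material
7 | methyl 2-methoxy-3-oxobutanoate (racemic) | COC(C(C)=O)C(=O)OC | intermediate
8 | methyl 2-methoxy-2-(2-methyl-1,3-dioxolan-2-yl)acetate (racemic) | COC(C(=O)OC)C1(C)OCCO1 | intermediate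
9 | sodium 2-methoxy-2-(2-methyl-1,3-dioxolan-2-yl)acetate (racemic) | COC(C(=O)[O-])C1(C)OCCO1.[Na+] | intermediate
10 | 2-methoxy-2-(2-methyl-1,3-dioxolan-2-yl)acetyl chloride (racemic) | COC(C(=O)Cl)C1(C)OCCO1 | intermediate
11 | ethyl 4-(benzyloxy)-5-[2-(benzyloxy)-4-methoxyphenyl]-2-[2-methoxy-2-(2-methyl-1,3-dioxolan-2-yl)acetyl]-3,5-dioxopentanoate (diastereomer mixture, keto form drawn) | CCOC(=O)C(C(=O)C(OC)C1(C)OCCO1)C(=O)C(OCc1ccccc1)C(=O)c1ccc(OC)cc1OCc1ccccc1 | intermediate
12 | ethyl 5-(benzyloxy)-6-[2-(benzyloxy)-4-methoxyphenyl]-2-[methoxy(2-methyl-1,3-dioxolan-2-yl)methyl]-4-oxo-4H-pyran-3-carboxylate (racemic, not isolated) | CCOC(=O)c1c(C(OC)C2(C)OCCO2)oc(-c2ccc(OC)cc2OCc2ccccc2)c(OCc2ccccc2)c1=O | intermediate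
13 | ethyl 5-(benzyloxy)-6-[2-(benzyloxy)-4-methoxyphenyl]-2-(1-methoxy-2-oxopropyl)-4-oxo-4H-pyran-3-carboxylate (racemic) | CCOC(=O)c1c(C(OC)C(C)=O)oc(-c2ccc(OC)cc2OCc2ccccc2)c(OCc2ccccc2)c1=O | intermediate
14 | 3-(benzyloxy)-2-[2-(benzyloxy)-4-methoxyphenyl]-8-methoxy-6,8-dihydro-4H-chromene-4,5,7-trione (racemic keto tautomer of 15, not isolated) | COC1C(=O)CC(=O)c2c1oc(-c1ccc(OC)cc1OCc1ccccc1)c(OCc1ccccc1)c2=O | intermediate
15 | 3-(benzyloxy)-2-[2-(benzyloxy)-4-methoxyphenyl]-5,7-dihydroxy-8-methoxy-4H-chromen-4-one | COc1ccc(-c2oc3c(OC)c(O)cc(O)c3c(=O)c2OCc2ccccc2)c(OCc2ccccc2)c1 | intermediate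
16 | 3-(benzyloxy)-2-[2-(benzyloxy)-4-methoxyphenyl]-5-hydroxy-7,8-dimethoxy-4H-chromen-4-one | COc1ccc(-c2oc3c(OC)c(OC)cc(O)c3c(=O)c2OCc2ccccc2)c(OCc2ccccc2)c1 | intermediate
17 | 3,5,2'-trihydroxy-7,8,4'-trimethoxyflavone | COc1ccc(-c2oc3c(OC)c(OC)cc(O)c3c(=O)c2O)c(O)c1 | target

**Step count**

Total: 12 steps. Longest linear sequence: 9 steps (6 → 7 → 8 → 9 → 10 → 11 → 13 → 15 → 16 → 17; steps 4 to 12).

**Steps most likely to fail**

1. Step 10 (key step). The ester is deactivated while the C8 anion is delocalised into ring C, so the methyl enolate may fail to add to it. O-acylation to an enol lactone or opening of the pyranone by alkoxide could then consume the material.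
Fallback by classical flavone chemistry, setting out from Weinreb amide 3 and coming back at target 17. Reduction of 3 with i-Bu2AlH (THF, −78 °C) gives 2-(benzyloxy)-4-methoxybenzaldehyde F1. Claisen–Schmidt condensation of F1 with commercial 1-(2-hydroxy-3,4,6-trimethoxyphenyl)ethanone (KOH, EtOH, rt) gives (E)-3-[2-(benzyloxy)-4-methoxyphenyl]-1-(2-hydroxy-3,4,6-trimethoxyphenyl)prop-2-en-1-one F2. Oxidative cyclisation through its only free phenol (I2 cat., DMSO, 120 °C) gives 2-[2-(benzyloxy)-4-methoxyphenyl]-5,7,8-trimethoxy-4H-chromen-4-one F3. Dimethyldioxirane (acetone/CH2Cl2, 0 °C) epoxidises the C2=C3 bond to 1a-[2-(benzyloxy)-4-methoxyphenyl]-4,5,7-trimethoxy-1a,7a-dihydro-7H-oxireno[2,3-b]chromen-7-one F4, which p-TsOH opens to 2-[2-(benzyloxy)-4-methoxyphenyl]-3-hydroxy-5,7,8-trimethoxy-4H-chromen-4-one F5. BCl3 (CH2Cl2, −78 → 0 °C) then removes the benzyl ether and the chelated 5-O-methyl group, leaves the 7-, 8- and 4'-methyl ethers, and gives 17.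

2. Step 8. Acylation may go to the wrong site (an enol oxygen of the diketone or C4), and 5 may lactonise to a 4-hydroxy-2-pyranone with loss of ethanol before C2 is acylated.
Fallback by reversing the order of the two C–C bond formations, setting out from 4 and 10 and coming back at 11. Keto ester 4, which has a single acidic methylene, is acylated with 10 (MgCl2, pyridine, CH2Cl2) to give ethyl 4-(benzyloxy)-2-[2-methoxy-2-(2-methyl-1,3-dioxolan-2-yl)acetyl]-3-oxobutanoate F6. Its dianion (LiN(i-Pr)2, 3 equiv, THF, −78 °C; the triacylmethane proton first, then the less hindered CH2OBn) is aroylated with Weinreb amide 3 to give 11 after acid work-up.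

3. Step 9. The dioxolane may be lost before ring closure, so that the freed methyl ketone competes as the electrophile and closes the wrong pyranone. Lactonisation of the aroyl enol onto the ester may also overtake the slow closure onto the hindered, branched acyl group.
Fallback that closes ring C first on an unhindered, ketal-free acyl group and adds the acetyl group afterwards, setting out from 5 and coming back at 13. Diketo ester 5 is acylated with commercial methoxyacetyl chloride (MgCl2, pyridine) to give ethyl 4-(benzyloxy)-5-[2-(benzyloxy)-4-methoxyphenyl]-2-(methoxyacetyl)-3,5-dioxopentanoate F7. Cyclodehydration (p-TsOH, 4 Å sieves, CH2Cl2) gives ethyl 5-(benzyloxy)-6-[2-(benzyloxy)-4-methoxyphenyl]-2-(methoxymethyl)-4-oxo-4H-pyran-3-carboxylate F8. Deprotonation of its vinylogous CH2OMe group (LiN(SiMe3)2, 2.2 equiv, THF, −78 °C) and acetylation with N-methoxy-N-methylacetamide give 13 after acid work-up.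

**Further compounds**

F1 | step 10 | 2-(benzyloxy)-4-methoxybenzaldehyde | COc1ccc(C=O)c(OCc2ccccc2)c1
F2 | step 10 | (E)-3-[2-(benzyloxy)-4-methoxyphenyl]-1-(2-hydroxy-3,4,6-trimethoxyphenyl)prop-2-en-1-one | COc1ccc(/C=C/C(=O)c2c(OC)cc(OC)c(OC)c2O)c(OCc2ccccc2)c1
F3 | step 10 | 2-[2-(benzyloxy)-4-methoxyphenyl]-5,7,8-trimethoxy-4H-chromen-4-one | COc1ccc(-c2cc(=O)c3c(OC)cc(OC)c(OC)c3o2)c(OCc2ccccc2)c1
F4 | step 10 | 1a-[2-(benzyloxy)-4-methoxyphenyl]-4,5,7-trimethoxy-1a,7a-dihydro-7H-oxireno[2,3-b]chromen-7-one (racemic, cis-fused) | COc1ccc(C23OC2C(=O)c2c(OC)cc(OC)c(OC)c2O3)c(OCc2ccccc2)c1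
F5 | step 10 | 2-[2-(benzyloxy)-4-methoxyphenyl]-3-hydroxy-5,7,8-trimethoxy-4H-chromen-4-one | COc1ccc(-c2oc3c(OC)c(OC)cc(OC)c3c(=O)c2O)c(OCc2ccccc2)c1
F6 | step 8 | ethyl 4-(benzyloxy)-2-[2-methoxy-2-(2-methyl-1,3-dioxolan-2-yl)acetyl]-3-oxobutanoate (diastereomer mixture) | CCOC(=O)C(C(=O)COCc1ccccc1)C(=O)C(OC)C1(C)OCCO1
F7 | step 9 | ethyl 4-(benzyloxy)-5-[2-(benzyloxy)-4-methoxyphenyl]-2-(methoxyacetyl)-3,5-dioxopentanoate (diastereomer mixture) | CCOC(=O)C(C(=O)COC)C(=O)C(OCc1ccccc1)C(=O)c1ccc(OC)cc1OCc1ccccc1
F8 | step 9 | ethyl 5-(benzyloxy)-6-[2-(benzyloxy)-4-methoxyphenyl]-2-(methoxymethyl)-4-oxo-4H-pyran-3-carboxylate | CCOC(=O)c1c(COC)oc(-c2ccc(OC)cc2OCc2ccccc2)c(OCc2ccccc2)c1=O
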